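The earlier runs and the new flask stem from a simulated flask with constants of no real substance; noise was put on by code.

**Common curve.** At 2.50 h the south-east run holds 3.76 mM of target and the west run 3.78 mM, though west was charged with more solid substrate. So we reckon target in concentration and ask how long the flask's 14 mM of solid lasts.

| setting | south-east | west | flask |
|---|---|---|---|
| solid substrate | 0.020 M | 0.031 M | 0.014 M |
| remark | run made earlier | run made earlier |  |
| time |  |  | 30 h |

- south-east (time / h: target / %): 0.833: 6.9; 1.33: 11.9; 2.50: 18.8; 4.00: 23.1; 6.00: 23.5; 10.0: 12.1; 20.0: 9.9
- west (time / h: target / %): 0.833: 5.0; 1.33: 8.3; 2.50: 12.2; 4.00: 14.7; 6.00: 16.5; 10.0: 18.3; 20.0: 10.6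

(standard deviation of a reading: 0.5 percentage points)

- solid, in amounts per volume of the solution: solid substrate
- at the start none of the solid substrate is in solution

- time, not beyond 30 h, at which the flask holds most target
- the amount of target, in percent of the solid substrate charged, at that time

**First estimate.** We take each run's peak as the moment its solid ends, and define the feed rate r as the charge divided by that peak time; a constant r would be a zero-order feed. The two highest readings of the south-east run stand at 4.00 h and 6.00 h; we put its peak midway, at 5.00 h, so r reads 4.00 mM h⁻¹. At that r the flask's solid lasts 3.50 h.

**First doubt.** Taking the west run's highest reading, at 10.0 h, as its peak, its feed rate r, charge over peak time, reads 3.10 mM h⁻¹, lower than south-east. So r, as read, is not constant, and we give up the zero-order picture. We draw a line through the two values and put our first answer back in: at 3.50 h r reads 4.27 mM h⁻¹, which gives 3.28 h.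

**Second doubt.** How much target does the flask hold by then? We assume it stays on the common curve. Between its readings at 2.50 h and 4.00 h, the south-east curve gives 4.21 mM at 3.28 h. For the flask that is 30.1 %, and we commit to it, though the peak may round off a little lower.

**The forecast.** It gives 3.2 h (from 2.3 h to 4.2 h) and 29 % (from 25 % to 33 %), holding that “while solid remains, target formation doesn't depend on loading”. Our time is slightly later and our amount slightly higher.

**The flask.** The flask peaks at 3.37 h with 30.6 % of target. Its solid substrate stands at 3.97 % at 3.00 h and 0 % at 3.37 h.

    solid substrate ⇌ starting material, rate k1*(cs1 - [starting material]) while solid is left; crystals form when [starting material] > cs1 (solubility = 6.90 mM, k = 0.0243 min⁻¹)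
    isomer of the product A ⇌ isomer of the product B (K = 0.472, k = 0.0198 min⁻¹)
    target ⇌ isomer of the product A (K = 5.80, k = 0.0120 min⁻¹)
    starting material ⇌ target (K = 3.00, k = 0.0161 min⁻¹)

**What follows.** The flask's r comes to 4.15 mM h⁻¹, above the west value. Target's forward loss to isomer of the product A has a half-life of 0.96 h, short against the 30 h allowed, and at 30.0 h the flask holds 10.1 % of target. For the neighbour flask at 0.056 M, the west r gives a charge lasting about 18.1 h. Computed, that neighbour's solid substrate stands at 0 % at 30.0 h, and its highest target is 14.5 %.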